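Solid X cannot become Z directly in this flask: it has to dissolve as Q and pass through D first.

X 0.25 M; time 50 s

    Q → D (k1 = 1.4 s⁻¹)
    D ⇌ Z (K2 = 2.8, k2 = 0.24 s⁻¹)
    D ⇌ J (K3 = 2.2, k3 = 0.089 s⁻¹)
    X ⇌ Q, rate k4*(cs4 - [Q]) while solid is left; crystals form when [Q] > cs4 (cs4 = 0.091 M, k4 = 0.039 s⁻¹)

1. Z at 50 s, in percent of the X charged
2. concentration of Q in solution at 50 s, in percent of saturation

Reckoned by hand in fractions of the charge, the curve of Q starts with slope 0.0142 s⁻¹ and bends on the scale of its half-life by step 1, 0.50 s, much shorter than the run. Its level takes two rounds. With dissolution at full drive, step 1 balances it at 2.79% of saturation; that level takes the same share off the drive, and the second round gives 2.71%, or 0.986% of the charge. Step 1 is much faster, so dissolution is the rate-limiting step and the solid falls in a straight line. The emptying time, the charge divided by this steady dissolution rate, is 72.4 s.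

Z starts flat, with D standing between it and Q. Taking the split among D, Z and J as immediate, Z holds its equilibrium share of what has passed through, 46.7%. Z then climbs with slope 0.00645 s⁻¹, and that share is also the reckoned level it runs into after a second knee at the emptying time. The asked time comes before that knee, with 69.1% of the charge dissolved. Less the Q in solution, this hand reckoning commits to 31.8% for Z.

The forecast gives 33.4% and 2.7%, above the hand reckoning on Z, and its ground is this: “Q is consumed far faster than the solid dissolves”.

The simulation gives 33.3% and 2.71%, so the forecast stands within its margin on both.

This flask is not at rest at 50 s, which is short of the reckoned emptying time of 72.4 s: X still stands at 30.9%, beside Z at 33.3%. Ten times the time brings X to 0% and lifts Z by 13 percentage points to 46.7%, close to the reckoned level, with J at 36.7% and D at 16.7%. The neighbour flask, charged with 0.10 M of X, has a reckoned emptying time of 29.0 s, shorter than its run, and at 50.0 s it holds X at 0% and Z at 49.3%.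

The numbers come from no measurement; the flask was simulated.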